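## The problem

The target **25** is a longipinane. A cyclobutane (C4–C5–C11–C10) has both diagonals bridged on opposite faces: C4/C11 by C3–C2–C1 (ring A, six-membered, with the C1 ketone and the C3 methyl) and C5/C10 by C6–C7–C8–C9 (ring C, seven-membered, with the C6 gem-dimethyl group and the two angelates). These longipinane locants are used for every intermediate, including the bicyclic ones and the lower homologue that lacks C8.

Four of the seven stereocentres (C4, C5, C10, C11) are locked to one another by the cage and amount to one decision, the absolute sense. C3, C7 and C9 are separate problems.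

The C10 methyl leans over ring A, so reagents reach C3 from the side of the C5–H bridge. The target has its C3 methyl on that side, so the methyl, not a hydrogen, must be the group that arrives.

The ring C bridge lies on a local mirror plane of the cage (C4 and C11 look alike from below). The cage therefore gives almost no bias at C7 or C9: one of them needs reagent control, and the other can be tied to it through the anti relationship of the two oxygens.

The angelates isomerise to tiglates under acid, base, heat or nucleophiles and are Michael acceptors, so they must come last. Both carbinol carbons are neopentyl-like (C7 next to C6, C9 next to quaternary C10).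

The feature that allows the key step is C8. It is a plain methylene between the two oxygenated carbons, and C9 is bonded to the bridgehead C10, which cannot enolise and migrates poorly. Without C8, ring C is the six-membered bridge C5–C6–C7–C9–C10 of a tricyclo[4.4.0.0(2,7)]decane, whose cyclobutane can be closed from a cis-decalin. C8 can then be inserted next to a C9 ketone.

## Retrosynthesis

**Ester C–O bonds.** Cutting both acyl–oxygen bonds of **25** gives diol **22** and angelic acid **23**. Any earlier acylation would expose the angelates to enolates, cuprates and acid. The precursor keeps all seven stereocentres and only needs a double acylation of two hindered alcohols that does not isomerise the Z double bond.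

**C3–CH3 bond.** Cutting the methyl from **22** leads to the C3-unsubstituted enone **20**. The alternative, a methyl carried from a methyl-bearing dienophile, would leave C3 to hydrogenation or enolate protonation, and both deliver hydrogen from the open face and give the C3 epimer. In the cis-decalin the required methyl would be axial and 1,3 to a ketal oxygen, so it would not survive equilibration. Hydrogenation of a C2=C3 methyl enone in the tricycle fails for the same reason. Conjugate addition of a methyl group to **20** uses the same facial bias in the right sense. The forward step must add anti to the C10 methyl bridge.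

**C2=C3 unsaturation and the ketal.** Enone **20** comes from ketone **18** through its silyl enol ether. Only C2 can be enolised, because C11 is a bridgehead, and the silylation also covers the two hydroxyls. **18** comes from ketal **17** by hydrolysis. Up to that point the ketal is what keeps C1 distinct from C9.

**C9–H and C7–O.** Diol **17** is traced to β-hydroxy ketone **16** by a hydroxyl-directed reduction, which fixes the anti relationship internally. **16** is traced to enone **14** by conjugate borylation and oxidation. Epoxidation or oxa-Michael addition would rely on substrate bias that the cage does not offer. The copper boryl addition accepts a chiral ligand.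

**C7=C8.** Enone **14** comes from ketone **13** by dehydrogenation. C8 is the only enolisable position, so there is no regiochemical question.

**C7–C8 and C8–C9 (key).** Removing C8 from **13** gives the lower homologue **10** and trimethylsilyldiazomethane **11**. The neighbouring cuts would close the seven-membered ring end to end between hindered carbons, or build the cyclobutane inside a medium ring. Here ring C grows from a six-membered ring that decalin chemistry can supply. The forward reaction must insert on the C7 side of the carbonyl.

**C4–C10.** Of the four cyclobutane bonds of **10**, only C4–C10 pairs a carbon α to a carbonyl (C10, next to C9) with a secondary electrophilic carbon (C4). Closing C5–C11 would need displacement beside the quaternary C6. The precursor is the cis-decalin keto mesylate **9** with three defined stereocentres. The closure must be C-alkylation with inversion at C4, and C10 must already carry its methyl because it becomes a bridgehead.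

**C10–CH3 and adjustment of ring A.** **9** comes from alcohol **8**, and **8** from hydroxy ketone **7** by kinetic methylation on the side away from the gem-dimethyl group. **7** comes from silyl enol ether **6**, whose equatorial C4 hydroxyl is the thermodynamic alcohol of ketone **5**. **5** is the hydrogenation product of adduct **4**.

**C5–C6 and C10–C11.** Adduct **4** is the Diels–Alder product of diene **2** and the quinone monoketal **3**. The monoketal is preferred to the quinone because it has one carbonyl, which fixes the regiochemistry (the nucleophilic CH2 terminus adds β to it). It also cannot aromatise and delivers C1 already protected. The diene places the oxygen on C9 and the gem-dimethyl group on C6. **2** is the silyl dienol ether of mesityl oxide **1**. A chiral Lewis acid is asked to choose the face, which sets C5 and C11 and with them the whole cage.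

## Roads not taken

**Alternative 1:** The cut is the cyclobutane bond C5–C11, made by ring contraction. Photolysis of the α-diazo ketone A2 (a bicyclo[4.2.1]nonanone) would shift C5 from C1 to C11, and methanol would trap the ketene as the bicyclo[4.1.1]octane diester A1.

- Merits: the four-membered ring comes from a reliable photochemical contraction, not from an SN2 closure at a quaternary carbon. The C7 and C9 oxygens are in place, as silyl ethers, before the cage exists. In that respect this road is better than the chosen one, which has to rely on a ligand-controlled borylation late in the route.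
- Weak points: A2 already needs five stereocentres (C4, C5, C7, C9, C10) on a bridged medium ring, and its assembly is the real synthesis. C11 is set only by protonation of the ketene adduct. After A1, ring A still has to be closed (Dieckmann condensation, decarboxylation) and the C3 methyl is still missing.
- Comparison: the chosen plan reaches the complete ring system in nine steps from two commodity compounds, and its ring-forming events are one cycloaddition, one alkylation and the insertion.

**Alternative 2:** A class 1 sesquiterpene cyclase would fold farnesyl diphosphate A4 into α-longipinene A3, forming C5–C6, C5–C11 and C4–C10 in one active site.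

- Merits: for the carbon skeleton nothing chemical competes. One step gives all fifteen carbons, the cage and C10 in a single enantiomer.
- Weak points: A3 is a hydrocarbon. C1 is allylic and could be oxidised, but C7 and C9 are unactivated methylenes next to quaternary carbons with no directing group, and their oxygens must end up anti. Reduction of C2=C3 would again deliver hydrogen from the open face, which gives the wrong C3 epimer. A cyclase of the correct enantiomeric series would also have to be expressed and supplied with A4.
- Comparison: the chosen plan is far longer to the skeleton, but every oxygen is placed through a carbonyl handle by a step that can be defended.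

**Alternative 3:** A prochiral cyclobutanone A6 would be annulated with (E)-but-2-enal A7 under secondary-amine catalysis (C3–C4 by Michael addition, then C1–C11 by aldol) to give the bicyclo[3.1.1]heptanone A5.

- Merits: the cyclobutane is bought, not made. Absolute configuration comes from a desymmetrisation, with no hindered cycloaddition. A5 already has the C3 methyl in the right configuration, which the chosen plan pays for with a late dehydrogenation and a cuprate addition.
- Weak points: A5 contains only ring A and the four-membered ring, with C5 as a carbonyl. Ring C must still be grown. That means attaching the quaternary C6 to C5, removing the C5 oxygen with the right configuration, closing a seven-membered ring onto C9, and then setting C7 and C9. The annulation itself, through a strained cyclobutanone enamine to a bridged aldol, is not an established reaction.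
- Comparison: in the chosen plan ring C arrives in the first C–C bond-forming step and the full skeleton follows from one insertion. Alternative 3 moves the difficulty into a long second half.

Key step: step 9

Assumption: the sense of induction of the two chiral catalysts (steps 2 and 11) is written for the antipodes named; if the first adduct or boronate proves to have the opposite configuration, the mirror-image catalyst or ligand is used and nothing else changes.

## Route

Step 1
Reactants: 1 4-methylpent-3-en-2-one
Product: 2 triisopropyl[(4-methylpenta-1,3-dien-2-yl)oxy]silane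
Conditions: LiN(i-Pr)2, THF, −78 °C; i-Pr3SiOTf, −78 → 0 °C
Reagents that add atoms: triisopropylsilyl trifluoromethanesulfonate, CC(C)[Si](OS(=O)(=O)C(F)(F)F)(C(C)C)C(C)C
Why: Kinetic deprotonation at the α′ methyl gives the cross-conjugated lithium dienolate, and O-silylation gives the 2-silyloxy diene (silyl dienol ether formation).

Step 2
Reactants: 2 triisopropyl[(4-methylpenta-1,3-dien-2-yl)oxy]silane; 3 1,4-dioxaspiro[4.5]deca-6,9-dien-8-one
Product: 4 cis-fused cycloadduct (C1 dioxolane; C2=C3; C4 ketone; C7=C9 silyl enol ether; H5 and H11 cis)
Conditions: N-protonated (R)-3,3-diphenyl-1-(2-methylphenyl)tetrahydro-1H,3H-pyrrolo[1,2-c][1,3,2]oxazaborole bis(trifluoromethanesulfonyl)imide (20 mol %), CH2Cl2, −78 → −20 °C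
Reagents that add atoms: none
Why: Chiral Lewis acid-catalysed Diels–Alder reaction of a quinone monoketal with a 2-silyloxy diene; the nucleophilic CH2 terminus (C10) bonds to the β-carbon C11 and the substituted terminus C6 to C5, suprafacial addition gives the cis fusion, and the catalyst selects the face of the enone double bond, which sets C5 and C11. The ketal prevents aromatisation of the adduct.

Step 3
Reactants: 4 cis-fused cycloadduct
Product: 5 saturated C4 ketone (C2 and C3 now methylenes)
Conditions: H2 (1 atm), Pd/C, EtOAc, 20 °C
Reagents that add atoms: none
Why: Chemoselective catalytic hydrogenation of the conjugated disubstituted alkene; the trisubstituted silyl enol ether next to the quaternary C6 should be left untouched, and no stereocentre is formed.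

Step 4
Reactants: 5 saturated C4 ketone
Product: 6 C4 alcohol with the hydroxyl equatorial on the face of H5 and H11
Conditions: Li, NH3(l), THF, EtOH, −78 °C; NH4Cl
Reagents that add atoms: none
Why: Dissolving-metal reduction gives the thermodynamically preferred alcohol; the decalin prefers the chair in which C10 is axial on ring A (the other chair puts C1 syn-axial to a C6 methyl), and there the stable, equatorial hydroxyl lies on the face of H5 and H11, which sets C4. The silyl enol ether keeps C9 out of the reduction.

Step 5
Reactants: 6 C4 alcohol
Product: 7 hydroxy ketone (C9 ketone; C4 hydroxyl)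
Conditions: Bu4NF, THF, 0 °C
Reagents that add atoms: none
Why: Fluoride cleavage of the silyl enol ether releases the C9 ketone; C5 and C11 are not α to a carbonyl at this stage and cannot epimerise.

Step 6
Reactants: 7 hydroxy ketone
Product: 8 C10-methyl hydroxy ketone (C10 epimers)
Conditions: LiN(i-Pr)2 (2.2 equiv), THF, −78 °C; MeI, −78 → −30 °C
Reagents that add atoms: iodomethane, CI
Why: Kinetic enolate alkylation of the alkoxide–enolate dianion; deprotonation occurs at C10 and not at the neopentyl C7, and the lithium alkoxide is not methylated at low temperature. The C10 configuration is irrelevant because C10 is re-enolised in step 8.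

Step 7
Reactants: 8 C10-methyl hydroxy ketone
Product: 9 keto mesylate
Conditions: MsCl, Et3N, CH2Cl2, 0 °C
Reagents that add atoms: methanesulfonyl chloride, CS(=O)(=O)Cl
Why: Sulfonylation of the secondary alcohol with retention at C4; the amine is too weak a base to enolise the ketone.

Step 8
Reactants: 9 keto mesylate
Product: 10 tricyclic keto ketal (the lower homologue lacking C8)
Conditions: KOt-Bu, t-BuOH/THF, 25 → 50 °C
Reagents that add atoms: none
Why: Intramolecular ketone enolate C-alkylation (SN2, 4-exo-tet), the known way to close the cyclobutane of tricyclo[4.4.0.0(2,7)]decanones; under equilibrating conditions only the C10 enolate, axial on ring A, can reach the rear of the equatorial C4–O bond, so C4 is inverted and the quaternary C10 is fixed by the cage. The equatorial mesylate has no anti-periplanar hydrogen, which slows E2.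

Step 9
Reactants: 10 tricyclic keto ketal; 11 trimethylsilyldiazomethane
Product: 13 3-demethyllongipinane-1,9-dione 1-(ethylene ketal), via α-trimethylsilyl ketone 12 (not isolated)
Conditions: AlMe3, CH2Cl2, −78 → −20 °C; then K2CO3, MeOH, 20 °C
Reagents that add atoms: none
Why: AlMe3 binds the C9 carbonyl and the diazo carbon of 11 adds to it, giving a β-aluminoxy diazonium betaine; loss of N2 is concerted with the 1,2-shift of the anti-periplanar bond, so the new carbon C8 ends up between C7 and C9 (bonds C7–C8 and C8–C9). The closest known reaction type is the organoaluminium-promoted homologation of cyclohexanones to cycloheptanones with trimethylsilyldiazomethane. Ring C grows from six to seven members by insertion, so no ring is closed end to end and the cage is never opened. No stereocentre is created in the isolated product, since C8 is a methylene after desilylation and the cyclobutane centres are untouched. The selectivity needed is migration of C7 and not C10: in the betaine the Me3Si group avoids the quaternary bridgehead C10, which places N2 anti to C7, and the less substituted carbon is the one that normally migrates under these conditions. The first-formed α-silyl ketone 12 is less electrophilic than 10, which should stop a second insertion. Methanolysis then removes silicon without touching the dioxolane.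

Step 10
Reactants: 13 3-demethyllongipinane-1,9-dione 1-(ethylene ketal)
Product: 14 7-en-9-one (C7=C8 conjugated to the C9 ketone)
Conditions: LiN(i-Pr)2, THF, −78 °C; N-tert-butylbenzenesulfinimidoyl chloride, −78 °C
Reagents that add atoms: none
Why: Mukaiyama dehydrogenation: the lithium enolate, which can form only toward C8 because C10 is a bridgehead, is sulfenylated at C8 and the adduct eliminates the sulfenamide to give the enone.

Step 11
Reactants: 14 7-en-9-one
Product: 16 7-hydroxy-9-ketone (C7–O on the side of ring C that faces C4), via β-boryl ketone 15 (not isolated)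
Conditions: CuCl (5 mol %), NaOt-Bu (10 mol %), (R)-1-[(S)-2-(diphenylphosphino)ferrocenyl]ethyldicyclohexylphosphine (5 mol %), B2pin2, MeOH, THF, 20 °C; then 30% H2O2, pH 7 phosphate buffer, 0 °C
Reagents that add atoms: hydrogen peroxide, OO; bis(pinacolato)diboron, CC1(C)OB(OC1(C)C)B2OC(C)(C)C(C)(C)O2 (its boron stays only in 15)
Why: Copper-catalysed conjugate borylation of a cyclic enone followed by C–B oxidation with retention; because the cage gives almost no facial bias, the chiral bisphosphine on copper is expected to decide the C7 configuration.

Step 12
Reactants: 16 7-hydroxy-9-ketone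
Product: 17 anti-7,9-diol ketal
Conditions: Me4NBH(OAc)3, MeCN/AcOH, −30 °C
Reagents that add atoms: none
Why: Evans–Saksena reduction: the C7 hydroxyl exchanges onto boron and hydride is delivered intramolecularly to C9 from the side of the C7 oxygen, so the new C9–O bond is anti to it (C9 set); the hindered ketone should not react with the reagent intermolecularly.

Step 13
Reactants: 17 anti-7,9-diol ketal
Product: 18 7,9-dihydroxy-3-demethyllongipinan-1-one
Conditions: 1 M HCl, THF, 20 °C
Reagents that add atoms: water, O
Why: Acid hydrolysis of the dioxolane; the secondary alcohols do not ionise under these conditions.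

Step 14
Reactants: 18 7,9-dihydroxy-3-demethyllongipinan-1-one
Product: 20 7,9-bis(trimethylsilyloxy)-3-demethyllongipin-2-en-1-one, via tris-silylated enol ether 19 (not isolated)
Conditions: Me3SiOTf, Et3N, CH2Cl2, 0 °C; then Pd(OAc)2, MeCN, 20 °C
Reagents that add atoms: trimethylsilyl trifluoromethanesulfonate, C[Si](C)(C)OS(=O)(=O)C(F)(F)F
Why: Saegusa–Ito oxidation: the C1 ketone can enolise only toward C2 (C11 is a bridgehead), the silyl enol ether is dehydrogenated by Pd(OAc)2 to the C2=C3 enone, and the same silylation protects both hydroxyls.

Step 15
Reactants: 20 7,9-bis(trimethylsilyloxy)-3-demethyllongipin-2-en-1-one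
Product: 22 7,9-dihydroxylongipinan-1-one, via bis(trimethylsilyl) ether 21 (not isolated)
Conditions: Me2CuLi (from MeLi and CuI), Et2O, −78 → −30 °C; then 1 M HCl, THF, 0 °C
Reagents that add atoms: lithium dimethylcuprate, [Li+].C[Cu-]C
Why: Cuprate conjugate addition to a bicyclo[3.1.1]heptenone; the methyl group on C10 blocks one face of the enone, so the methyl is delivered to C3 from the side of the C5–H bridge, as with other bridged enones of this type, which sets C3 as in the target. The acidic work-up removes the silyl ethers.

Step 16
Reactants: 22 7,9-dihydroxylongipinan-1-one; 23 angelic acid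
Product: 25 7,9-bis(angeloyloxy)longipinan-1-one, via mixed anhydride 24 (not isolated)
Conditions: 2,4,6-trichlorobenzoyl chloride, Et3N, toluene, 20 °C; then 22, 80 °C
Reagents that add atoms: 2,4,6-trichlorobenzoyl chloride, O=C(Cl)c1c(Cl)cc(Cl)cc1Cl (its acyl group stays only in 24)
Why: Yamaguchi-type acylation through the mixed anhydride, the standard way to make angelates without Z to E isomerisation; no nucleophilic catalyst is used, and the alcohol attacks the less hindered angeloyl carbonyl.

## Compound list

1 | 4-methylpent-3-en-2-one (mesityl oxide) | CC(=O)C=C(C)C | starting material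
2 | triisopropyl[(4-methylpenta-1,3-dien-2-yl)oxy]silane | C=C(O[Si](C(C)C)(C(C)C)C(C)C)C=C(C)C | intermediate
3 | 1,4-dioxaspiro[4.5]deca-6,9-dien-8-one (1,4-benzoquinone monoethylene ketal) | O=C1C=CC2(OCCO2)C=C1 | starting material
4 | (4a'S,8a'S)-5',5'-dimethyl-7'-(triisopropylsilyloxy)-4a',5',8',8a'-tetrahydro-4'H-spiro[1,3-dioxolane-2,1'-naphthalen]-4'-one, cis-fused | O=C1C=CC2(OCCO2)[C@H]3CC(O[Si](C(C)C)(C(C)C)C(C)C)=CC(C)(C)[C@@H]13 | intermediate
5 | (4a'S,8a'S)-2',3'-dihydro derivative of 4 (saturated C4 ketone, cis-fused) | O=C1CCC2(OCCO2)[C@H]3CC(O[Si](C(C)C)(C(C)C)C(C)C)=CC(C)(C)[C@@H]13 | intermediate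
6 | (4'R,4a'S,8a'S)-alcohol from 5; C4 hydroxyl cis to H5 and H11; silyl enol ether retained | O[C@@H]1CCC2(OCCO2)[C@H]3CC(O[Si](C(C)C)(C(C)C)C(C)C)=CC(C)(C)[C@@H]13 | intermediate
7 | (4'R,4a'S,8a'S)-4'-hydroxy-5',5'-dimethyloctahydrospiro[1,3-dioxolane-2,1'-naphthalen]-7'-one (C9 ketone) | O[C@@H]1CCC2(OCCO2)[C@H]3CC(=O)CC(C)(C)[C@@H]13 | intermediate
8 | 8'-methyl derivative of 7 (methyl on C10, both C10 epimers; C4, C5, C11 as in 7) | O[C@@H]1CCC2(OCCO2)[C@H]3C(C)C(=O)CC(C)(C)[C@@H]13 | intermediate
9 | methanesulfonate of 8 (C4–O cis to H5 and H11; both C10 epimers) | CS(=O)(=O)O[C@@H]1CCC2(OCCO2)[C@H]3C(C)C(=O)CC(C)(C)[C@@H]13 | intermediate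
10 | 1,8,8-trimethylspiro[tricyclo[4.4.0.0(2,7)]decane-3,2'-[1,3]dioxolan]-10-one; cyclobutane C4–C5–C11–C10 configured as in 25; C9 ketone, C1 dioxolane, no C8, no C3 methyl | C1C(=O)[C@]2(C)[C@@H]3[C@@H]([C@H]2C4(OCCO4)CC3)C1(C)C | intermediate
11 | trimethylsilyldiazomethane | C[Si](C)(C)C=[N+]=[N-] | starting material
12 | 8-trimethylsilyl derivative of 13 (α-silyl ketone, C8 configuration undefined) | C1C([Si](C)(C)C)C(=O)[C@]2(C)[C@@H]3[C@@H]([C@H]2C4(OCCO4)CC3)C1(C)C | intermediate
13 | 3-demethyllongipinane-1,9-dione 1-(ethylene ketal); cage as in 25 | C1CC(=O)[C@]2(C)[C@@H]3[C@@H]([C@H]2C4(OCCO4)CC3)C1(C)C | intermediate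
14 | 3-demethyllongipin-7-ene-1,9-dione 1-(ethylene ketal) | C1=CC(=O)[C@]2(C)[C@@H]3[C@@H]([C@H]2C4(OCCO4)CC3)C1(C)C | intermediate
15 | 7-(pinacolatoboryl) derivative of 13; boron on the side of ring C facing C4 | CC1(C)OB(OC1(C)C)[C@@H]2CC(=O)[C@]3(C)[C@@H]4[C@@H]([C@H]3C5(OCCO5)CC4)C2(C)C | intermediate
16 | 7-hydroxy derivative of 13; C7–O on the side of ring C facing C4 | O[C@@H]1CC(=O)[C@]2(C)[C@@H]3[C@@H]([C@H]2C4(OCCO4)CC3)C1(C)C | intermediate
17 | anti-7,9-dihydroxy-3-demethyllongipinan-1-one ethylene ketal; C9–O on the side facing C11 | O[C@@H]1C[C@@H](O)[C@]2(C)[C@@H]3[C@@H]([C@H]2C4(OCCO4)CC3)C1(C)C | intermediate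
18 | anti-7,9-dihydroxy-3-demethyllongipinan-1-one | O[C@@H]1C[C@@H](O)[C@]2(C)[C@@H]3[C@@H]([C@H]2C(=O)CC3)C1(C)C | intermediate
19 | 1,7,9-tris(trimethylsilyloxy)-3-demethyllongipin-1-ene (silyl enol ether C1=C2) | C[Si](C)(C)O[C@@H]1C[C@@H](O[Si](C)(C)C)[C@]2(C)[C@@H]3[C@@H]([C@H]2C(O[Si](C)(C)C)=CC3)C1(C)C | intermediate
20 | 7,9-bis(trimethylsilyloxy)-3-demethyllongipin-2-en-1-one | C[Si](C)(C)O[C@@H]1C[C@@H](O[Si](C)(C)C)[C@]2(C)[C@@H]3[C@@H]([C@H]2C(=O)C=C3)C1(C)C | intermediate
21 | 7,9-bis(trimethylsilyloxy)longipinan-1-one; C3 methyl on the side of the C5–H bridge | C[Si](C)(C)O[C@@H]1C[C@@H](O[Si](C)(C)C)[C@]2(C)[C@@H]3[C@@H]([C@H]2C(=O)C[C@H]3C)C1(C)C | intermediate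
22 | (3R,4S,5S,7R,9R,10R,11R)-7,9-dihydroxylongipinan-1-one | O[C@@H]1C[C@@H](O)[C@]2(C)[C@@H]3[C@@H]([C@H]2C(=O)C[C@H]3C)C1(C)C | intermediate
23 | angelic acid, (Z)-2-methylbut-2-enoic acid | C/C=C(/C)C(=O)O | starting material
24 | (Z)-2-methylbut-2-enoic 2,4,6-trichlorobenzoic anhydride | C/C=C(/C)C(=O)OC(=O)c1c(Cl)cc(Cl)cc1Cl | intermediate
25 | (3R,4S,5S,7R,9R,10R,11R)-7,9-bis[(Z)-2-methylbut-2-enoyloxy]longipinan-1-one (CNP0283599.1) | C/C=C(/C)C(=O)O[C@@H]1C[C@@H](OC(=O)/C(C)=C\C)[C@]2(C)[C@@H]3[C@@H]([C@H]2C(=O)C[C@H]3C)C1(C)C | target

## Step count and risks

Total step count: 16. Longest linear sequence: 16 steps (1 → 25); compounds 3, 11 and 23 enter as purchased materials.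

**Step 9 (key step).** The C9 carbonyl sits between a neopentyl methylene and a quaternary bridgehead, so addition of the bulky silyldiazomethane may be slow. The betaine could then close to the epoxide, or part of the material could rearrange by migration of C10. The Lewis acid may also attack the dioxolane on long exposure.
Fallback, from 10 back to 14: kinetic enolisation of 10 (LiN(i-Pr)2, Me3SiCl), which can only go toward C7, gives the trimethylsilyl enol ether F1. Cyclopropanation with Et2Zn and CH2I2 gives the siloxycyclopropane F2. FeCl3 in DMF cleaves the internal cyclopropane bond to the ring-enlarged β-chloro ketone F3, and NaOAc in methanol eliminates HCl to give enone 14. This replaces steps 9 and 10. The same bonds C7–C8 and C8–C9 are formed, but the regiochemistry is fixed by the position of the enol ether, not by migratory aptitude.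

**Step 2.** The cis methyl on the C6 terminus disfavours the s-cis diene, so cycloaddition may be slower than protodesilylation of 2. A Mukaiyama–Michael addition might also stop before ring closure, the strong acid might ionise the ketal, or face selection might be incomplete with this hindered diene.
Fallback, from 2 and 3 back to 6: the uncatalysed cycloaddition in toluene at 110 °C gives 4 together with its mirror-image adduct F4. Steps 3 and 4 on the racemate give 5 with the mirror-image ketone F5 and 6 with the mirror-image alcohol F6. Esterification with (S)-2-methoxy-2-phenylacetic acid (DCC, DMAP) gives the O-methylmandelate ester F7 of 6 and the diastereomeric ester F8 of the mirror-image alcohol, which are separated by chromatography. K2CO3 in methanol releases 6 from F7.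

**Step 8.** A four-membered ring and a quaternary centre form in one event, so closure may be slow. The tetrasubstituted enolate may then be alkylated on oxygen by the hard sulfonate, giving a bridged enol ether, or the mesylate may be lost by elimination.
Fallback, from 5 back to 10: the softer iodide is made by inversion from the epimeric alcohol. LiBH(s-Bu)3 reduces 5 from the open face to the axial C4-epimeric alcohol F9. Bu4NF gives the epimeric hydroxy ketone F10, and LiN(i-Pr)2 then MeI gives its C10-methyl derivative F11. I2, PPh3 and imidazole (Appel reaction, inversion) give the equatorial iodide F12, which has the C4 configuration of 9. KOt-Bu in t-BuOH then closes it to 10.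

**Step 11.** The two faces of the enone are almost equivalent, so face selection rests on the ligand alone and may be incomplete. Addition next to the quaternary C6 may also be sluggish.
Fallback, from 14 back to 17: the borylation is run with an achiral phosphine and the C7-epimeric mixture of 16 is oxidised with Dess–Martin periodinane to the 7,9-dione F13. Asymmetric hydrogenation with RuCl2[(S)-BINAP] under H2 in methanol, the known route from 1,3-diketones to anti-1,3-diols, then sets C7 and C9 together by catalyst control and gives 17. This replaces step 12 as well.

**Step 16.** Both hydroxyls are neopentyl-like, so acylation may stop at the monoester. The heating needed to force the second acylation may isomerise angelate to tiglate.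
Fallback, from 22 back to 25: both hydroxyls are acylated with 2-[bis(2,2,2-trifluoroethoxy)phosphoryl]propanoic acid (DCC, DMAP) to the bis(phosphonopropionate) F14. A double Still–Gennari olefination (KN(SiMe3)2, 18-crown-6, acetaldehyde, THF, −78 °C) then builds both Z-configured 2-methylbut-2-enoates on the molecule and gives 25.

## Further compounds

F1 | step 9 | trimethylsilyl enol ether of 10 (C7=C9) | C1=C(O[Si](C)(C)C)[C@]2(C)[C@@H]3[C@@H]([C@H]2C4(OCCO4)CC3)C1(C)C
F2 | step 9 | siloxycyclopropane from F1 (new CH2 bridging C7 and C9; either face) | C12CC1(O[Si](C)(C)C)[C@]3(C)[C@@H]4[C@@H]([C@H]3C5(OCCO5)CC4)C2(C)C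
F3 | step 9 | 7-chloro derivative of 13 (C7 configuration undefined) | ClC1CC(=O)[C@]2(C)[C@@H]3[C@@H]([C@H]2C4(OCCO4)CC3)C1(C)C
F4 | step 2 | mirror-image adduct, enantiomer of 4 | O=C1C=CC2(OCCO2)[C@@H]3CC(O[Si](C(C)C)(C(C)C)C(C)C)=CC(C)(C)[C@H]13
F5 | step 2 | mirror-image ketone, enantiomer of 5 | O=C1CCC2(OCCO2)[C@@H]3CC(O[Si](C(C)C)(C(C)C)C(C)C)=CC(C)(C)[C@H]13
F6 | step 2 | mirror-image alcohol, enantiomer of 6 | O[C@H]1CCC2(OCCO2)[C@@H]3CC(O[Si](C(C)C)(C(C)C)C(C)C)=CC(C)(C)[C@H]13
F7 | step 2 | (S)-O-methylmandelate ester of 6 | CO[C@H](C(=O)O[C@@H]1CCC2(OCCO2)[C@H]3CC(O[Si](C(C)C)(C(C)C)C(C)C)=CC(C)(C)[C@@H]13)c1ccccc1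
F8 | step 2 | (S)-O-methylmandelate ester of F6 | CO[C@H](C(=O)O[C@H]1CCC2(OCCO2)[C@@H]3CC(O[Si](C(C)C)(C(C)C)C(C)C)=CC(C)(C)[C@H]13)c1ccccc1
F9 | step 8 | C4 epimer of 6 (hydroxyl trans to H5 and H11) | O[C@H]1CCC2(OCCO2)[C@H]3CC(O[Si](C(C)C)(C(C)C)C(C)C)=CC(C)(C)[C@@H]13
F10 | step 8 | C4 epimer of 7 | O[C@H]1CCC2(OCCO2)[C@H]3CC(=O)CC(C)(C)[C@@H]13
F11 | step 8 | C4 epimer of 8 (both C10 epimers) | O[C@H]1CCC2(OCCO2)[C@H]3C(C)C(=O)CC(C)(C)[C@@H]13
F12 | step 8 | keto iodide, iodine in place of the mesylate of 9 (cis to H5 and H11) | I[C@@H]1CCC2(OCCO2)[C@H]3C(C)C(=O)CC(C)(C)[C@@H]13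
F13 | step 11 | 3-demethyllongipinane-1,7,9-trione 1-(ethylene ketal) | O=C1CC(=O)[C@]2(C)[C@@H]3[C@@H]([C@H]2C4(OCCO4)CC3)C1(C)C
F14 | step 16 | 7,9-bis{2-[bis(2,2,2-trifluoroethoxy)phosphoryl]propanoyloxy}longipinan-1-one | CC(C(=O)O[C@@H]1C[C@@H](OC(=O)C(C)P(=O)(OCC(F)(F)F)OCC(F)(F)F)[C@]2(C)[C@@H]3[C@@H]([C@H]2C(=O)C[C@H]3C)C1(C)C)P(=O)(OCC(F)(F)F)OCC(F)(F)F
A1 | alternative 1 | bicyclo[4.1.1]octane diester (product of the Wolff contraction) | CC(C)(C)[Si](C)(C)O[C@@H]1C[C@@H](O[Si](C)(C)C(C)(C)C)[C@]2(C)[C@@H](CCC(=O)OC)[C@@H]([C@H]2C(=O)OC)C1(C)C
A2 | alternative 1 | α-diazo ketone of the bicyclo[4.2.1]nonanone (diazo at C11, carbonyl C1) | CC(C)(C)[Si](C)(C)O[C@@H]1C[C@@H](O[Si](C)(C)C(C)(C)C)[C@]2(C)[C@@H](CCC(=O)OC)[C@@H](C(=O)C2=[N+]=[N-])C1(C)C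
A3 | alternative 2 | α-longipinene of the target enantiomeric series | C1CC[C@]2(C)[C@@H]3[C@@H]([C@H]2CC=C3C)C1(C)C
A4 | alternative 2 | (2E,6E)-farnesyl diphosphate | CC(C)=CCC/C(C)=C/CC/C(C)=C/COP(=O)(O)OP(=O)(O)O
A5 | alternative 3 | 2-hydroxy-4-methylbicyclo[3.1.1]heptan-6-one bearing the C10 methyl and silyloxymethyl groups | CC(C)(C)[Si](c1ccccc1)(c1ccccc1)OC[C@]2(C)[C@@H]3C(=O)[C@H]2[C@@H](O)C[C@H]3C
A6 | alternative 3 | 3-[(tert-butyldiphenylsilyloxy)methyl]-3-methylcyclobutan-1-one | O=C1CC(C)(CO[Si](c2ccccc2)(c2ccccc2)C(C)(C)C)C1
A7 | alternative 3 | (E)-but-2-enal | C/C=C/C=O
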